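(The runs come from a simulation for substances that don't exist, and the scatter is random.)

18.9 h is the charge turnover time: the time per whole charge of solid substrate turned into target at the slope of the zeta run between its first and last readings, a climb read here as a zero-order stretch, though the zeta run itself stops at 68%.

- zeta: solid substrate 2 M; second substrate 1 M; gas 200 mM (held); run made earlier
- flask: solid substrate 2.0 M; second substrate 2.00 M; gas 200 mM (held); time 20 h

- zeta (time / h: target / %): 5.00: 15; 6.00: 19; 8.00: 35; 10.0: 43; 12.0: 50; 15.0: 68

(standard deviation of a reading: 2 percentage points)

- when, up to 20 h, the flask holds most target
- the amount of target, in percent of the solid substrate charged, at that time
- the first time at which target reaches 25%, in the same percent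

- as a solid, counted per litre of solution: solid substrate
- at the start none of reagent is dissolved
- steps under discussion: starting material + reagent -> target; starting material + second substrate -> cross product; gas <-> reagent; second substrate + reagent -> second product; solid substrate <-> starting material
- at the start none of the solid substrate is in solution

Reading down the zeta table, the line through the first and last rows puts 41.5% at 10.0 h, where the row shows 43%, and each reading scatters by 2 percentage points. Running that line back from the first row reaches zero target at 2.17 h, a delay read from the zeta readings, and that is the second number the column gives.

The reckoning here, which is not the forecast's, assumes that the delay scales with the second substrate charge, an assumption one run cannot test, so that twice the charge gives the new flask a delay of 4.34 h. Counting turnovers from there, the estimate for the new flask is 83.0% of a charge by 20 h, less than one whole charge, so the best time is taken as 20 h, and 25% is counted at 9.06 h.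

The forecast gives 20 h, 50% and 11 h, holding that “Doubling the second substrate should therefore slow target formation”; its amount is lower than this count.

The flask gives its most target at 20.0 h, 81.9%, and reaches the asked level at 7.75 h.

    starting material + reagent → target (k = 0.0398 /M/min)
    starting material + second substrate → cross product (k = 0.00312 /M/min)
    gas ⇌ reagent, rate k3*(csat - [reagent]) (kL = 0.165 /min)
    second substrate + reagent → second product (k = 0.0156 /M/min)
    solid substrate ⇌ starting material, rate k5*(cs5 - [starting material]) while solid is left; crystals form when [starting material] > cs5 (solubility = 1.50 M, k = 0.00146 /min)

Target in this flask stands at 35.5% at 10.0 h and 66.0% at 16.0 h, which as a turnover time is 19.7 h, beside the 18.9 h read from the zeta run. The neighbouring flask, like this one but with 1.2 M of second substrate, has a counted delay of 2.60 h and a count of 92.2% of a charge by 20 h, and at that time it holds 87.2% of target.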